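## Structural features

The target is a biflavonoid. An upper flavan-3-ol (benzo ring A, pyran ring C, pyrogallol ring B; one phenol at C7, no oxygen at C5) is bonded through C4 to C8 of a lower dihydroflavonol (rings D, F and E, ring E again a pyrogallol). Upper C2, C3 and C4 are contiguous stereocentres, (2R,3S,4S), with aryl, hydroxyl and ring D mutually trans. Lower C2 and C3, (2R,3R), are also trans, and ring D alone separates the two sets. Both halves hold the same motif, a 3,4,5-trioxygenated aryl group on a benzylic C–O carbon next to a secondary carbinol, with the same absolute sense. Fragile elements are the two pyrogallol rings (air oxidation), the α-hydroxy ketone of ring F (enolisation at C3, opening of O1–C2 under base), the benzylic C2–O1 bonds and the doubly benzylic C4–C8 bond. The real difficulty is the C4–C8 bond: C8 lies between the two oxygen-bearing carbons of ring D (C7 and C8a), the site that electrophilic substitution of a resorcinol avoids, and C4 must form trans to C3. The key step exploits exactly this arrangement: a cation at upper C4 is strongly stabilised by ring D, and ring A, tethered through O1–C2–C3, can capture it at C4a and close ring C.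

## Logic of the disconnections

23 from 22. The eight benzyl–oxygen bonds are cut. The free polyphenol is too oxidation-prone to carry, so hydrogenolysis is the only final operation. All earlier chemistry then runs on stable ethers. The last step must spare the aryl ketone, the two ring C–O benzylic bonds and the C4–C8 bond.

22 from 20 (through 21). Lower O1–C2 is cut, opening ring F. That bond is benzylic and anti to the C3 oxygen, the signature of a trans-epoxide opened with inversion by the ring D phenol ortho to the carbonyl. Ring F and both lower stereocentres reduce to one epoxide, and both ring D oxygens can carry the same acid-labile acetal. The forward step must free the phenols and close at the benzylic carbon without ionising it.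

20 from 16 and 17 (through 18 and 19). The bond between lower C4 and C4a is cut. The lower half becomes an electrophile and ring D a nucleophile made by bromine–lithium exchange; the position of the bromine in 16 fixes where the carbonyl carbon goes. No Friedel–Crafts acylation, no enone and no catalyst-controlled epoxidation of a large substrate are needed. The exchange must outrun any deprotonation, and 19 needs one reoxidation.

17 from 4. Only an oxidation level changes. The lower epoxide has the same substituents and the same absolute sense as the epoxide that leads to the upper unit, so one asymmetric step serves both halves. The oxidation must leave the epoxide intact.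

16 from 14. Upper C4–C4a is cut, opening ring C. A cation at C4 flanked by the two ring D oxygens is easy to form, and ring A sits in a 1,6-relation to it. The precursor is acyclic with only two fixed stereocentres. The forward step must choose ring A over ring B, the carbon para to the benzyloxy group over the one between the oxygens, and the face anti to the C3 benzyloxy group.

14 from 10 and 12 (through 13). Upper C4–C8 is cut. The carbon between the two ring D oxygens is the most acidic one, so an aryllithium forms exactly where electrophilic substitution would not go. Ring D arrives as a simple arene that already carries its bromine. Metalation must occur between the acetal oxygens without disturbing the bromine, and 10 must add without enolising.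

12 from 11. One C–Br bond is cut; the position para to one acetal oxygen and ortho to the other is the natural site of bromination.

10 from 6 (through 7, 8 and 9). No skeletal bond is cut. The secondary hydroxyl must become a benzyl ether while the primary one becomes the aldehyde; a temporary primary ether and one oxidation do this. The temporary group must not migrate under base.

6 from 4 and 5. Upper O1–C2 is cut. The benzylic C–O bond anti to the C3 oxygen again points to an epoxide opened with inversion, and the erythro product maps onto a 2,3-trans flavan. Ring A arrives as a simple phenol. The phenoxide must attack the benzylic carbon only.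

4 from 3, 2 and 1. The epoxide C–O bonds and then the alkene are cut, leading back to a commercial aldehyde. The allylic alcohol allows reagent-controlled epoxidation, which sets four of the five stereocentres of the target (two per half).

## Other disconnections considered

Alternative 1: The cut removes lower C4a–C8a and C5–C6, so ring D itself is built last between the two halves. Diene A2, a 1-methoxy-1,3-bis(trimethylsilyloxy)buta-1,3-diene whose central carbon carries the benzylated upper flavan through C4, would add to terminal ynone A3, which holds ring E and the protected syn-diol. Loss of methanol would aromatise the adduct to resorcinol ketone A1.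
- In favour: the polarity of the partners fixes the ring D substitution pattern unambiguously. On this point it is better than the chosen plan, which relies on a directed lithiation next to a bromine. It is also highly convergent, and A1 is only a Mitsunobu-type closure and deprotections away from the lower ring system.
- Against: A2 derives from a β-keto ester with a bulky flavan-4-yl group on its α-carbon. Making that C4–C bond with 3,4-trans control is the same stereochemical problem as in the chosen plan, moved to a poorer nucleophile. A centrally substituted diene of this size should be reluctant to reach the s-cis form and is hydrolytically fragile. A3 is an epimerisable α-alkoxy ketone and may react in a Michael mode.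
- Comparison: structurally it builds a ring that can be bought, whereas the chosen plan builds ring C, which must be made in any case. Mechanistically both rely on polarity control, pericyclic there and cationic here. In step count the separate routes to A2 and A3 are expected to exceed the sixteen steps of the chosen plan.

Alternative 2: The cut is lower O1–C2. Epoxychalcone A5, with a benzyl ether at C7 and a methoxymethyl ether on the oxygen ortho to the carbonyl, would lose the acetal in methanolic HCl. The freed phenol would open the epoxide at the benzylic carbon to give A4, the nona-O-benzyl ether of the target with a free lower C3 hydroxyl.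
- In favour: the closure is stereospecific and of a known type. Only one hydroxyl is free in A4, which should make it easier to handle than 22; on that point it is better than the chosen plan.
- Equal: the chosen plan contains the same bond formation as step 15, so on mechanism the two are equals.
- Against as the governing disconnection: it simplifies only ring F and leaves the C4–C8 bond and the three upper stereocentres unanswered. A5 needs the two ring D oxygens told apart and, if made from a chalcone, a catalyst-controlled epoxidation of a large ortho-substituted enone.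
- Comparison: the chosen plan keeps both ring D oxygens as the same acetal throughout and takes the epoxide from 4. This should save about three steps and one uncertain asymmetric step, at the price of a second free phenol in 21 and 22.

Alternative 3: The cut removes upper O1–C2 and C3–C4 together. A chiral phosphoric acid would dehydrate o-hydroxybenzhydrol A7 to an o-quinone methide, which would add (E)-β-silylstyrene A8 in an inverse-demand hetero-Diels–Alder reaction to give 3-silylflavan A6. A Tamao–Fleming oxidation would then convert C–Si into the C3 hydroxyl with retention.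
- In favour: ring C and its three stereocentres come from two simple partners in one step. The alkene geometry translates into the 2,3-trans relation and silicon steers the regiochemistry. For the upper unit it is clearly better on step economy, roughly five steps against eleven.
- Against: one catalyst would have to control both the absolute configuration and the endo/exo question that decides the 3,4 relation. The styrene offers no hydrogen-bonding group, and the quinone methide carries a 2,6-disubstituted aryl group on its exocyclic carbon. The oxidation must cope with a hindered secondary silane. A6 needs a further benzylation and, as drawn, has no handle on ring D for the lower unit.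
- Comparison: both plans close ring C through a ring D-substituted, quinone-methide-like electrophile and are equal in leaving ring D as a bis-acetal. The alternative is shorter but puts all stereochemical risk in one step without close precedent. The chosen plan is longer, but each stereocentre has an independent, established source.

Key step: step 11

Remarks on the chemistry:
- 14 and 16 are the cyclisation precursor and its product. Ring D carries, beside its two acetal groups, one bromine meta to the reacting carbon. It is a spectator in the key step and later marks the carbon that receives the carbonyl group.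
- The tartrate in step 3 must be the L-(+) enantiomer to reach the (2S,3S)-epoxide.
- Compounds with ring D on upper C4 (16 onwards) are expected to show slowly interconverting rotamers about C4–C8; each is treated as one compound.
- Positions are numbered as in flavans, rings A, C, B above and D, F, E below.

## Route

Step 1
Reactants: 1 3,4,5-tris(benzyloxy)benzaldehyde
Product: 2 ethyl (E)-3-[3,4,5-tris(benzyloxy)phenyl]prop-2-enoate
Conditions: (EtO)2P(O)CH2CO2Et, NaH, THF, 0 °C → rt
Reagents that add atoms: triethyl phosphonoacetate, CCOC(=O)CP(=O)(OCC)OCC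
Why: Horner–Wadsworth–Emmons olefination; the stabilised phosphonate anion should give the (E)-enoate.

Step 2
Reactants: 2 ethyl (E)-cinnamate
Product: 3 (E)-3-[3,4,5-tris(benzyloxy)phenyl]prop-2-en-1-ol
Conditions: i-Bu2AlH (2.5 equiv), CH2Cl2, −78 → 0 °C; aq. potassium sodium tartrate
Reagents that add atoms: none
Why: 1,2-reduction of a conjugated ester by an aluminium hydride; alkene and benzyl ethers are inert.

Step 3
Reactants: 3 (E)-allylic alcohol
Product: 4 [(2S,3S)-3-[3,4,5-tris(benzyloxy)phenyl]oxiran-2-yl]methanol
Conditions: Ti(OiPr)4 (10 mol %), L-(+)-diethyl tartrate (12 mol %), t-BuOOH, 4 Å MS, CH2Cl2, −20 °C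
Reagents that add atoms: tert-butyl hydroperoxide, CC(C)(C)OO
Why: Sharpless asymmetric epoxidation; with the L-(+)-tartrate ligand oxygen should be delivered to the face that gives the (2S,3S)-epoxide, which sets both stereocentres; the twisted para ether makes this aryl group only a weak donor, so the epoxide should survive.

Step 4
Reactants: 4 epoxy alcohol; 5 3-(benzyloxy)phenol
Product: 6 (2S,3R)-3-[3-(benzyloxy)phenoxy]-3-[3,4,5-tris(benzyloxy)phenyl]propane-1,2-diol
Conditions: 5 (1.5 equiv), NaOH (aq.), 1,4-dioxane–H2O, 70 °C
Reagents that add atoms: none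
Why: phenoxide opening of a 3-aryl-2,3-epoxy alcohol at the benzylic carbon, a known SN2 process with inversion; the erythro product corresponds to a 2,3-trans flavan.

Step 5
Reactants: 6 diol
Product: 7 (2S,3R)-3-[3-(benzyloxy)phenoxy]-3-[3,4,5-tris(benzyloxy)phenyl]-1-(trityloxy)propan-2-ol
Conditions: Ph3CCl, Et3N, DMAP (cat.), CH2Cl2, rt
Reagents that add atoms: trityl chloride, ClC(c1ccccc1)(c1ccccc1)c1ccccc1
Why: the bulky trityl group should etherify only the primary hydroxyl.

Step 6
Reactants: 7 trityl ether
Product: 8 (2S,3R)-2-(benzyloxy)-3-[3-(benzyloxy)phenoxy]-3-[3,4,5-tris(benzyloxy)phenyl]propyl trityl ether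
Conditions: NaH, BnBr, Bu4NI (cat.), DMF, 0 °C → rt
Reagents that add atoms: benzyl bromide, BrCc1ccccc1
Why: Williamson etherification of the secondary alkoxide; a trityl ether, unlike a silyl ether, cannot migrate to the alkoxide.

Step 7
Reactants: 8 benzyl trityl diether
Product: 9 (2S,3R)-2-(benzyloxy)-3-[3-(benzyloxy)phenoxy]-3-[3,4,5-tris(benzyloxy)phenyl]propan-1-ol
Conditions: TsOH·H2O (cat.), MeOH–CH2Cl2, rt
Reagents that add atoms: none
Why: acid-catalysed methanolysis through the trityl cation; benzyl ethers and the benzylic aryl ether should not ionise under catalytic acid at room temperature.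

Step 8
Reactants: 9 primary alcohol
Product: 10 (2R,3R)-2-(benzyloxy)-3-[3-(benzyloxy)phenoxy]-3-[3,4,5-tris(benzyloxy)phenyl]propanal
Conditions: Dess–Martin periodinane, pyridine, CH2Cl2, 0 °C → rt
Reagents that add atoms: none
Why: Dess–Martin oxidation under buffered, non-basic conditions should give the α-alkoxy aldehyde without epimerisation or β-elimination of the aryloxide; the C2 descriptor changes by priority only; 10 is used at once.

Step 9
Reactants: 11 1,3-bis(methoxymethoxy)benzene
Product: 12 1-bromo-2,4-bis(methoxymethoxy)benzene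
Conditions: NBS, MeCN, 0 °C → rt
Reagents that add atoms: N-bromosuccinimide, O=C1CCC(=O)N1Br
Why: electrophilic aromatic bromination at the unhindered carbon para to one acetal oxygen and ortho to the other; neutral conditions keep the acetals.

Step 10
Reactants: 12 aryl bromide; 10 aldehyde
Product: 14 (1RS,2S,3R)-2-(benzyloxy)-3-[3-(benzyloxy)phenoxy]-1-[3-bromo-2,6-bis(methoxymethoxy)phenyl]-3-[3,4,5-tris(benzyloxy)phenyl]propan-1-ol, via aryllithium 13 (not isolated)
Conditions: LiN(i-Pr)2, THF, −78 °C; then 10, −78 °C; aq. NH4Cl
Reagents that add atoms: none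
Why: directed ortho-metalation at the carbon flanked by both acetal groups (an amide base does not exchange the bromine), then 1,2-addition to the aldehyde; the C1 configuration is immaterial because both epimers ionise to the same cation.

Step 11
Reactants: 14 carbinol (C1 epimers)
Product: 16 (2R,3S,4S)-3,7-bis(benzyloxy)-4-[3-bromo-2,6-bis(methoxymethoxy)phenyl]-2-[3,4,5-tris(benzyloxy)phenyl]chromane, via benzylic cation 15 (not isolated)
Conditions: Sc(OTf)3 (10 mol %), 4 Å MS, CH2Cl2, −20 → 0 °C
Reagents that add atoms: none
Why: Sc(OTf)3 should ionise the C1 hydroxyl of either epimer of 14 to cation 15, which is delocalised onto the two ortho acetal oxygens of ring D, so both epimers converge. Ring A, tethered through O1–C2–C3, then attacks through its carbon ortho to O1 and para to the benzyloxy group and rearomatises; this is an intramolecular Friedel–Crafts alkylation, the known reaction type by which 3-aryloxy-1-arylpropan-1-ols give 4-arylchromans. Ring C closes as a six-membered ring, 6-endo-trig with respect to the attacking C4a–C8a bond of ring A, through a half-chair transition state. The new stereocentre C4 is controlled by C3: to avoid allylic 1,3-strain with an ortho substituent of ring D the C3–H bond lies in the plane of the cation, ring A adds on the face anti to the C3 benzyloxy group, and the C2 aryl, the C3 oxygen and ring D all end up pseudo-equatorial, which is the 2,3-trans-3,4-trans (4S) isomer. On ring A the only other ortho carbon lies between two oxygens and is more hindered, so the para-to-benzyloxy carbon should win. Capture by ring B would need a five-membered 5-endo closure to an indane, stereoelectronically far worse than the chroman closure, and dilution suppresses intermolecular alkylation. The bromine is meta to the cationic carbon and only a spectator; catalytic acid, low temperature and molecular sieves are chosen to preserve the acetals and to bind the water released.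

Step 12
Reactants: 4 epoxy alcohol
Product: 17 (2R,3S)-3-[3,4,5-tris(benzyloxy)phenyl]oxirane-2-carbaldehyde
Conditions: Dess–Martin periodinane, pyridine, CH2Cl2, 0 °C
Reagents that add atoms: none
Why: Dess–Martin oxidation of a 2,3-epoxy alcohol to the epoxy aldehyde leaves the epoxide untouched; both stereocentres are kept (the C2 descriptor changes by priority only); 17 is used fresh.

Step 13
Reactants: 16 aryl bromide; 17 epoxy aldehyde
Product: 19 {3-[(2R,3S,4S)-3,7-bis(benzyloxy)-2-[3,4,5-tris(benzyloxy)phenyl]chroman-4-yl]-2,4-bis(methoxymethoxy)phenyl}{(2S,3S)-3-[3,4,5-tris(benzyloxy)phenyl]oxiran-2-yl}methanol (carbinol epimers), via aryllithium 18 (not isolated)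
Conditions: t-BuLi (2.1 equiv), THF, −78 °C; then 17, −78 °C; aq. NH4Cl
Reagents that add atoms: none
Why: bromine–lithium exchange at −78 °C is much faster than deprotonation of benzylic ether positions and gives an aryllithium chelated by the adjacent acetal; 1,2-addition to the aldehyde should outrun epoxide opening; the carbinol configuration is removed in step 14.

Step 14
Reactants: 19 epoxy carbinol
Product: 20 {3-[(2R,3S,4S)-3,7-bis(benzyloxy)-2-[3,4,5-tris(benzyloxy)phenyl]chroman-4-yl]-2,4-bis(methoxymethoxy)phenyl}{(2R,3S)-3-[3,4,5-tris(benzyloxy)phenyl]oxiran-2-yl}methanone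
Conditions: Dess–Martin periodinane, pyridine, CH2Cl2, 0 °C → rt
Reagents that add atoms: none
Why: Dess–Martin oxidation of the benzylic secondary alcohol should give the trans-epoxy ketone with the (αR,βS) configuration inherited from 4.

Step 15
Reactants: 20 epoxy ketone
Product: 22 (2R,3R)-8-[(2R,3S,4S)-3,7-bis(benzyloxy)-2-[3,4,5-tris(benzyloxy)phenyl]chroman-4-yl]-3,7-dihydroxy-2-[3,4,5-tris(benzyloxy)phenyl]chroman-4-one, via diphenol epoxy ketone 21 (not isolated)
Conditions: HCl (1 M in MeOH), MeOH–THF, 50 °C
Reagents that add atoms: none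
Why: acid methanolysis removes both methoxymethyl acetals, and the freed phenol ortho to the carbonyl opens the epoxide at the benzylic carbon in a 6-endo-tet closure with inversion, a known route from such chalcone epoxides to trans-dihydroflavonols; lower C3 keeps its configuration and lower C2 becomes R.

Step 16
Reactants: 22 octa-O-benzyl ether
Product: 23 (2R,3R)-3,7-dihydroxy-8-[(2R,3S,4S)-3,7-dihydroxy-2-(3,4,5-trihydroxyphenyl)chroman-4-yl]-2-(3,4,5-trihydroxyphenyl)chroman-4-one
Conditions: H2 (1 atm), Pd(OH)2/C, THF–MeOH, rt; work-up under argon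
Reagents that add atoms: none
Why: hydrogenolysis of eight benzyl ethers; the aryl ketone, the cyclic benzylic C2–O1 bonds and the C4–C8 bond should resist at atmospheric pressure, and no stereocentre is touched.

## Compound list

1 | 3,4,5-tris(benzyloxy)benzaldehyde | O=Cc1cc(OCc2ccccc2)c(OCc2ccccc2)c(OCc2ccccc2)c1 | starting material
2 | ethyl (E)-3-[3,4,5-tris(benzyloxy)phenyl]prop-2-enoate | CCOC(=O)/C=C/c1cc(OCc2ccccc2)c(OCc2ccccc2)c(OCc2ccccc2)c1 | intermediate
3 | (E)-3-[3,4,5-tris(benzyloxy)phenyl]prop-2-en-1-ol | OC/C=C/c1cc(OCc2ccccc2)c(OCc2ccccc2)c(OCc2ccccc2)c1 | intermediate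
4 | [(2S,3S)-3-[3,4,5-tris(benzyloxy)phenyl]oxiran-2-yl]methanol | OC[C@@H]1O[C@H]1c1cc(OCc2ccccc2)c(OCc2ccccc2)c(OCc2ccccc2)c1 | intermediate
5 | 3-(benzyloxy)phenol | Oc1cccc(OCc2ccccc2)c1 | starting material
6 | (2S,3R)-3-[3-(benzyloxy)phenoxy]-3-[3,4,5-tris(benzyloxy)phenyl]propane-1,2-diol | OC[C@H](O)[C@@H](c1cc(OCc2ccccc2)c(OCc2ccccc2)c(OCc2ccccc2)c1)Oc1cccc(OCc2ccccc2)c1 | intermediate
7 | (2S,3R)-3-[3-(benzyloxy)phenoxy]-3-[3,4,5-tris(benzyloxy)phenyl]-1-(trityloxy)propan-2-ol | C(c1ccccc1)(c1ccccc1)(c1ccccc1)OC[C@H](O)[C@@H](c1cc(OCc2ccccc2)c(OCc2ccccc2)c(OCc2ccccc2)c1)Oc1cccc(OCc2ccccc2)c1 | intermediate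
8 | (2S,3R)-2-(benzyloxy)-3-[3-(benzyloxy)phenoxy]-3-[3,4,5-tris(benzyloxy)phenyl]propyl trityl ether | C(c1ccccc1)(c1ccccc1)(c1ccccc1)OC[C@H](OCc1ccccc1)[C@@H](c1cc(OCc2ccccc2)c(OCc2ccccc2)c(OCc2ccccc2)c1)Oc1cccc(OCc2ccccc2)c1 | intermediate
9 | (2S,3R)-2-(benzyloxy)-3-[3-(benzyloxy)phenoxy]-3-[3,4,5-tris(benzyloxy)phenyl]propan-1-ol | OC[C@H](OCc1ccccc1)[C@@H](c1cc(OCc2ccccc2)c(OCc2ccccc2)c(OCc2ccccc2)c1)Oc1cccc(OCc2ccccc2)c1 | intermediate
10 | (2R,3R)-2-(benzyloxy)-3-[3-(benzyloxy)phenoxy]-3-[3,4,5-tris(benzyloxy)phenyl]propanal | O=C[C@H](OCc1ccccc1)[C@@H](c1cc(OCc2ccccc2)c(OCc2ccccc2)c(OCc2ccccc2)c1)Oc1cccc(OCc2ccccc2)c1 | intermediate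
11 | 1,3-bis(methoxymethoxy)benzene | COCOc1cccc(OCOC)c1 | starting material
12 | 1-bromo-2,4-bis(methoxymethoxy)benzene | COCOc1ccc(Br)c(OCOC)c1 | intermediate
13 | [3-bromo-2,6-bis(methoxymethoxy)phenyl]lithium | [Li]c1c(OCOC)ccc(Br)c1OCOC | intermediate (not isolated)
14 | (1RS,2S,3R)-2-(benzyloxy)-3-[3-(benzyloxy)phenoxy]-1-[3-bromo-2,6-bis(methoxymethoxy)phenyl]-3-[3,4,5-tris(benzyloxy)phenyl]propan-1-ol | OC(c1c(OCOC)ccc(Br)c1OCOC)[C@H](OCc1ccccc1)[C@@H](c1cc(OCc2ccccc2)c(OCc2ccccc2)c(OCc2ccccc2)c1)Oc1cccc(OCc2ccccc2)c1 | intermediate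
15 | C1 benzylic cation of 14 | [CH+](c1c(OCOC)ccc(Br)c1OCOC)[C@H](OCc1ccccc1)[C@@H](c1cc(OCc2ccccc2)c(OCc2ccccc2)c(OCc2ccccc2)c1)Oc1cccc(OCc2ccccc2)c1 | intermediate (not isolated)
16 | (2R,3S,4S)-3,7-bis(benzyloxy)-4-[3-bromo-2,6-bis(methoxymethoxy)phenyl]-2-[3,4,5-tris(benzyloxy)phenyl]chromane | COCOc1ccc(Br)c(OCOC)c1[C@@H]1c2ccc(OCc3ccccc3)cc2O[C@H](c2cc(OCc3ccccc3)c(OCc3ccccc3)c(OCc3ccccc3)c2)[C@H]1OCc1ccccc1 | intermediate
17 | (2R,3S)-3-[3,4,5-tris(benzyloxy)phenyl]oxirane-2-carbaldehyde | O=C[C@@H]1O[C@H]1c1cc(OCc2ccccc2)c(OCc2ccccc2)c(OCc2ccccc2)c1 | intermediate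
18 | aryllithium from 16 (lithium in place of bromine) | COCOc1ccc([Li])c(OCOC)c1[C@@H]1c2ccc(OCc3ccccc3)cc2O[C@H](c2cc(OCc3ccccc3)c(OCc3ccccc3)c(OCc3ccccc3)c2)[C@H]1OCc1ccccc1 | intermediate (not isolated)
19 | {3-[(2R,3S,4S)-3,7-bis(benzyloxy)-2-[3,4,5-tris(benzyloxy)phenyl]chroman-4-yl]-2,4-bis(methoxymethoxy)phenyl}{(2S,3S)-3-[3,4,5-tris(benzyloxy)phenyl]oxiran-2-yl}methanol, carbinol epimers | COCOc1ccc(C(O)[C@@H]4O[C@H]4c2cc(OCc3ccccc3)c(OCc3ccccc3)c(OCc3ccccc3)c2)c(OCOC)c1[C@@H]1c2ccc(OCc3ccccc3)cc2O[C@H](c2cc(OCc3ccccc3)c(OCc3ccccc3)c(OCc3ccccc3)c2)[C@H]1OCc1ccccc1 | intermediate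
20 | {3-[(2R,3S,4S)-3,7-bis(benzyloxy)-2-[3,4,5-tris(benzyloxy)phenyl]chroman-4-yl]-2,4-bis(methoxymethoxy)phenyl}{(2R,3S)-3-[3,4,5-tris(benzyloxy)phenyl]oxiran-2-yl}methanone | COCOc1ccc(C(=O)[C@@H]4O[C@H]4c2cc(OCc3ccccc3)c(OCc3ccccc3)c(OCc3ccccc3)c2)c(OCOC)c1[C@@H]1c2ccc(OCc3ccccc3)cc2O[C@H](c2cc(OCc3ccccc3)c(OCc3ccccc3)c(OCc3ccccc3)c2)[C@H]1OCc1ccccc1 | intermediate
21 | 2,4-dihydroxyphenyl analogue of 20 (both acetals removed) | Oc1ccc(C(=O)[C@@H]4O[C@H]4c2cc(OCc3ccccc3)c(OCc3ccccc3)c(OCc3ccccc3)c2)c(O)c1[C@@H]1c2ccc(OCc3ccccc3)cc2O[C@H](c2cc(OCc3ccccc3)c(OCc3ccccc3)c(OCc3ccccc3)c2)[C@H]1OCc1ccccc1 | intermediate (not isolated)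
22 | (2R,3R)-8-[(2R,3S,4S)-3,7-bis(benzyloxy)-2-[3,4,5-tris(benzyloxy)phenyl]chroman-4-yl]-3,7-dihydroxy-2-[3,4,5-tris(benzyloxy)phenyl]chroman-4-one | O=C1c2ccc(O)c([C@@H]3c4ccc(OCc5ccccc5)cc4O[C@H](c4cc(OCc5ccccc5)c(OCc5ccccc5)c(OCc5ccccc5)c4)[C@H]3OCc3ccccc3)c2O[C@H](c2cc(OCc5ccccc5)c(OCc5ccccc5)c(OCc5ccccc5)c2)[C@H]1O | intermediate
23 | (2R,3R)-3,7-dihydroxy-8-[(2R,3S,4S)-3,7-dihydroxy-2-(3,4,5-trihydroxyphenyl)chroman-4-yl]-2-(3,4,5-trihydroxyphenyl)chroman-4-one | O=C1c2ccc(O)c([C@@H]3c4ccc(O)cc4O[C@H](c4cc(O)c(O)c(O)c4)[C@H]3O)c2O[C@H](c2cc(O)c(O)c(O)c2)[C@H]1O | target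

## Step count and least certain steps

Total: 16 steps. Longest linear sequence: 14 steps (steps 1–8, 10, 11, 13–16); steps 9 and 12 are one-step branches.

Step 11 (key step). The most likely failure is loss of selectivity in the capture of the cation: closure onto ring B, attack of ring A through its carbon between the two oxygens, poor facial selectivity at C4, or acid cleavage of an acetal once the cation collapses towards an o-quinone methide. The fallback reverses the order of the two bonds to C4; it sets out from 10 and returns at 16. A mild Lewis acid (MgBr2·OEt2, CH2Cl2, −20 °C) should make ring A add to the aldehyde of 10 para to its benzyloxy group, an intramolecular Friedel–Crafts hydroxyalkylation, to give (2R,3S)-3,7-bis(benzyloxy)-2-[3,4,5-tris(benzyloxy)phenyl]chroman-4-ol F1 as C4 epimers. Ionisation of F1 with BF3·OEt2 at low temperature in the presence of excess 4,6-dibromoresorcinol would give the ring A-stabilised flavan-4-yl cation. The phenol can attack only through its carbon between the hydroxyls, because the other activated positions carry bromine, and attack should occur anti to the C3 substituent as is usual for 2,3-trans flavan-4-yl cations. This would give the 3,4-trans 4-(3,5-dibromo-2,6-dihydroxyphenyl)flavan F2. Acetal formation (MOMCl, i-Pr2NEt) would give the bis(methoxymethyl) ether F3. One equivalent of n-BuLi at −78 °C followed by methanol would remove one of the two equivalent bromines and return 16.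

Step 10. The most likely failure is metalation at a carbon other than the one between the acetal groups (ortho to bromine, followed by bromine migration or aryne formation), or proton transfer from the α-alkoxy aldehyde with loss of the β-aryloxide instead of addition. The fallback replaces deprotonation by halogen–magnesium exchange; it sets out from 11 and returns at 14. 11 would be lithiated between its acetal groups with n-BuLi, the undisputed site when no bromine is present, and quenched with I2 to give 2-iodo-1,3-bis(methoxymethoxy)benzene F4. NBS would brominate F4 para to one acetal to give 1-bromo-3-iodo-2,4-bis(methoxymethoxy)benzene F5. Exchange with i-PrMgCl·LiCl at −40 °C, selective for iodine over bromine, would give [3-bromo-2,6-bis(methoxymethoxy)phenyl]magnesium chloride F6, a less basic nucleophile than 13, whose addition to 10 returns 14.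

Step 13. The most likely failure is decomposition or oligomerisation of the epoxy aldehyde before it is trapped, or quenching of the aryllithium by proton transfer. The fallback builds the epoxy ketone through an enone; it sets out from 16 and returns at 20. The aryllithium from 16 would be acylated with N-methoxy-N-methylacetamide to give the methyl ketone F7. Claisen–Schmidt condensation of F7 with 1 (KOH, EtOH–THF) would give the (E)-chalcone F8. A Juliá–Colonna epoxidation (poly-L-leucine, urea–H2O2, DBU, THF) is expected to deliver the (αR,βS)-epoxide, which is 20.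

Step 15. The most likely failure is ionisation of the protonated epoxide at the benzylic carbon before the phenol is free, which would erode the configuration of lower C2, allow capture by methanol or start an acyl shift. The fallback separates epoxide opening from ring closure; it sets out from 20 and returns at 22. Phenylmethanethiol and SnCl4 at −20 °C should open the epoxide of 20 at the benzylic carbon with the soft nucleophile and cleave both acetals, giving the β-benzylsulfanyl α-hydroxy ketone F9. Thiophilic activation with AgBF4 would then let the ortho phenol displace sulfur and close ring F, with the 2,3-trans ring as the expected main product, to return 22.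

## Further compounds

F1 | step 11 | (2R,3S)-3,7-bis(benzyloxy)-2-[3,4,5-tris(benzyloxy)phenyl]chroman-4-ol, C4 epimers | OC1c2ccc(OCc3ccccc3)cc2O[C@H](c2cc(OCc3ccccc3)c(OCc3ccccc3)c(OCc3ccccc3)c2)[C@H]1OCc1ccccc1
F2 | step 11 | 4,6-dibromo-2-[(2R,3S,4S)-3,7-bis(benzyloxy)-2-[3,4,5-tris(benzyloxy)phenyl]chroman-4-yl]benzene-1,3-diol | Oc1c(Br)cc(Br)c(O)c1[C@@H]1c2ccc(OCc3ccccc3)cc2O[C@H](c2cc(OCc3ccccc3)c(OCc3ccccc3)c(OCc3ccccc3)c2)[C@H]1OCc1ccccc1
F3 | step 11 | (2R,3S,4S)-3,7-bis(benzyloxy)-4-[3,5-dibromo-2,6-bis(methoxymethoxy)phenyl]-2-[3,4,5-tris(benzyloxy)phenyl]chromane | COCOc1c(Br)cc(Br)c(OCOC)c1[C@@H]1c2ccc(OCc3ccccc3)cc2O[C@H](c2cc(OCc3ccccc3)c(OCc3ccccc3)c(OCc3ccccc3)c2)[C@H]1OCc1ccccc1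
F4 | step 10 | 2-iodo-1,3-bis(methoxymethoxy)benzene | COCOc1cccc(OCOC)c1I
F5 | step 10 | 1-bromo-3-iodo-2,4-bis(methoxymethoxy)benzene | COCOc1ccc(Br)c(OCOC)c1I
F6 | step 10 | [3-bromo-2,6-bis(methoxymethoxy)phenyl]magnesium chloride | COCOc1ccc(Br)c(OCOC)c1[Mg]Cl
F7 | step 13 | 1-{3-[(2R,3S,4S)-3,7-bis(benzyloxy)-2-[3,4,5-tris(benzyloxy)phenyl]chroman-4-yl]-2,4-bis(methoxymethoxy)phenyl}ethan-1-one | COCOc1ccc(C(C)=O)c(OCOC)c1[C@@H]1c2ccc(OCc3ccccc3)cc2O[C@H](c2cc(OCc3ccccc3)c(OCc3ccccc3)c(OCc3ccccc3)c2)[C@H]1OCc1ccccc1
F8 | step 13 | (E)-1-{3-[(2R,3S,4S)-3,7-bis(benzyloxy)-2-[3,4,5-tris(benzyloxy)phenyl]chroman-4-yl]-2,4-bis(methoxymethoxy)phenyl}-3-[3,4,5-tris(benzyloxy)phenyl]prop-2-en-1-one | COCOc1ccc(C(=O)/C=C/c2cc(OCc3ccccc3)c(OCc3ccccc3)c(OCc3ccccc3)c2)c(OCOC)c1[C@@H]1c2ccc(OCc3ccccc3)cc2O[C@H](c2cc(OCc3ccccc3)c(OCc3ccccc3)c(OCc3ccccc3)c2)[C@H]1OCc1ccccc1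
F9 | step 15 | anti 3-(benzylsulfanyl)-2-hydroxy-1-{3-[(2R,3S,4S)-3,7-bis(benzyloxy)-2-[3,4,5-tris(benzyloxy)phenyl]chroman-4-yl]-2,4-dihydroxyphenyl}-3-[3,4,5-tris(benzyloxy)phenyl]propan-1-one | Oc1ccc(C(=O)[C@H](O)[C@H](SCc2ccccc2)c2cc(OCc3ccccc3)c(OCc3ccccc3)c(OCc3ccccc3)c2)c(O)c1[C@@H]1c2ccc(OCc3ccccc3)cc2O[C@H](c2cc(OCc3ccccc3)c(OCc3ccccc3)c(OCc3ccccc3)c2)[C@H]1OCc1ccccc1
A1 | alternative 1 | 2,4-dihydroxy-3-(upper flavan-4-yl)phenyl ketone with 2-benzyloxy-3-silyloxy side chain | O=C(c1ccc(O)c([C@@H]3c4ccc(OCc5ccccc5)cc4O[C@H](c4cc(OCc5ccccc5)c(OCc5ccccc5)c(OCc5ccccc5)c4)[C@H]3OCc3ccccc3)c1O)[C@H](OCc1ccccc1)[C@@H](O[Si](C)(C)C(C)(C)C)c1cc(OCc5ccccc5)c(OCc5ccccc5)c(OCc5ccccc5)c1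
A2 | alternative 1 | 1-methoxy-1,3-bis(trimethylsilyloxy)buta-1,3-diene bearing the benzylated upper flavan-4-yl group on C2 | C=C(O[Si](C)(C)C)C(=C(OC)O[Si](C)(C)C)[C@@H]1c2ccc(OCc3ccccc3)cc2O[C@H](c2cc(OCc3ccccc3)c(OCc3ccccc3)c(OCc3ccccc3)c2)[C@H]1OCc1ccccc1
A3 | alternative 1 | 4-(benzyloxy)-5-(tert-butyldimethylsilyloxy)-5-[3,4,5-tris(benzyloxy)phenyl]pent-1-yn-3-one, syn-diol series | C#CC(=O)[C@H](OCc1ccccc1)[C@@H](O[Si](C)(C)C(C)(C)C)c1cc(OCc2ccccc2)c(OCc2ccccc2)c(OCc2ccccc2)c1
A4 | alternative 2 | nona-O-benzyl ether of the target with free lower C3 hydroxyl | O=C1c2ccc(OCc5ccccc5)c([C@@H]3c4ccc(OCc5ccccc5)cc4O[C@H](c4cc(OCc5ccccc5)c(OCc5ccccc5)c(OCc5ccccc5)c4)[C@H]3OCc3ccccc3)c2O[C@H](c2cc(OCc5ccccc5)c(OCc5ccccc5)c(OCc5ccccc5)c2)[C@H]1O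
A5 | alternative 2 | (αR,βS)-epoxychalcone with ring D as 4-benzyl 2-methoxymethyl diether | COCOc1c(C(=O)[C@@H]4O[C@H]4c2cc(OCc3ccccc3)c(OCc3ccccc3)c(OCc3ccccc3)c2)ccc(OCc2ccccc2)c1[C@@H]1c2ccc(OCc3ccccc3)cc2O[C@H](c2cc(OCc3ccccc3)c(OCc3ccccc3)c(OCc3ccccc3)c2)[C@H]1OCc1ccccc1
A6 | alternative 3 | 2,3-trans-3,4-trans 3-(benzyldimethylsilyl)-4-[2,6-bis(methoxymethoxy)phenyl]flavan tetrabenzyl ether | COCOc1cccc(OCOC)c1[C@@H]1c2ccc(OCc3ccccc3)cc2O[C@H](c2cc(OCc3ccccc3)c(OCc3ccccc3)c(OCc3ccccc3)c2)[C@H]1[Si](C)(C)Cc1ccccc1
A7 | alternative 3 | [4-(benzyloxy)-2-hydroxyphenyl][2,6-bis(methoxymethoxy)phenyl]methanol | OC(c1ccc(OCc2ccccc2)cc1O)c1c(OCOC)cccc1OCOC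
A8 | alternative 3 | (E)-benzyldimethyl{2-[3,4,5-tris(benzyloxy)phenyl]ethenyl}silane | C[Si](C)(Cc1ccccc1)/C=C/c1cc(OCc2ccccc2)c(OCc2ccccc2)c(OCc2ccccc2)c1
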